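At early times X is what moves: it gives Z directly and, more slowly, D, which then gives Z, while J pairs with Z to form J.Z.

| flask | X | J | remark | time |
|---|---|---|---|---|
| midnight | 0.25 M | 1.10 equiv | a single well-mixed tank run continuously and read at steady state, 8.0 min in it on average |  |
| summer | 0.25 M | 1.10 equiv | everything together in a closed stirred flask, run for 8.0 min | 8.0 min |
| autumn | 0.25 M | 1.10 equiv (fed, over 4.00 min) | all but J at the start; J goes in evenly over 4.00 min, the run ends at 8.0 min | 8.0 min |
| noon | 0.25 M (fed, over 4.00 min) | 1.10 equiv | all but X at the start; X goes in evenly over 4.00 min, the run ends at 8.0 min | 8.0 min |

- the set-up with the highest amount of J.Z at the outlet or at the end, in percent of the X put in ("none" if the first two lie within 2 percentage points) (midnight / summer / autumn / noon / none)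
- amount of J.Z at the outlet or at the end, in percent of the X put in, midnight
- amount of J.Z at the outlet or at the end, in percent of the X put in, summer
- amount of J.Z at the outlet or at the end, in percent of the X put in, autumn
- amount of J.Z at the outlet or at the end, in percent of the X put in, noon

- the stated concentrations are those of everything mixed, before any reaction; amounts are the same in each set-up
- the feed brings no volume worth counting
- run time (summer): 8.0 min

    J + Z → J.Z (k1 = 0.0210 M⁻¹ s⁻¹)
    D → Z (k2 = 0.00206 s⁻¹)
    X → D (k3 = 0.00117 s⁻¹)
    X → Z (k4 = 0.0151 s⁻¹)

X lasts 1.02 min on average, and 92.8% of it takes the direct way. What I carry is the capture time, the reciprocal of the pairing constant times the X charge, the time in which J and Z at equal charged strength fall to half: 3.17 min. X goes sooner than Z is captured, so pairing is the rate-limiting step.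

J is charged at 1.10 equiv, so once X has turned over the gap between J and Z is small and nearly constant, and I freeze the two as equal. The yield is then the number of capture times in the usable run, over one plus that number.

In summer the usable run loses the life of X, which gives 2.20 capture times and 68.7%. In autumn J arrives on average at half the feed time, which is longer than the life of X, so I count from there and get 1.89 and 65.4%. In noon X arrives on average at half the feed time and then needs its life, so I get 1.57 and 61.0%. For midnight, I write the tank balance as the yield equal to the capture times in the mean stay times the square of the unpaired share, which gives 53.8%.

The opposite answer, "none", needs summer and autumn within 2 percentage points. I put them 3.3 points apart, which is 1.3 points clear of a tie.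

The forecast gives 51% for midnight, 70% for summer, 66% for autumn and 61% for noon, and says “the closed batch therefore wins”.

The simulation gives 51.1% for midnight, 70.2% for summer, 65.9% for autumn and 61.0% for noon, so summer leads autumn by 4.3 points.

Early Z is what the capture clock counts: taking the loss of X to Z away drops summer from 70.2% to 9.33%. A neighbour of noon with 0.42 M of X, its equivalents held, shortens the capture time to 1.89 min, which gives 2.63 capture times and 72.5%, and that flask reads 71.8%.

The numbers of this flask come from no measurement; the result is computed.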